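**Plan**
- Retrosynthesis: remove the three silyl groups; raise oxolane C2 to a lactone carbonyl; cut the C3–carbinol bond (aldol); cut O1–C5 and rejoin C5 to C2 (retro Baeyer–Villiger) to reach a 3-(arylmethyl)cyclobutanone; cut that into O-silyl eugenol and dichloroketene ([2+2]).
- Enabling feature: oxolane C4, which carries the arylmethyl group, lies between two ring CH2 groups (C5 on O1, and C3 once its carbinol arm is removed). With C2 as a carbonyl and O1 excised, C2, C3, C4 and C5 form a cyclobutanone with a mirror plane through C2 and C4, so its two α-CH2 groups are enantiotopic.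
- Forward: the four-membered carbocycle is made first ([2+2], dechlorination) and expanded to the five-membered O-heterocycle by oxygen insertion, which forms the O1–C5 bond. The aryl carbinol arm is then joined by aldol, the lactone C=O is taken down to CH2, and the silyl groups are removed.
- Stereochemistry: C4 comes from catalyst-controlled choice between the enantiotopic migrating CH2 groups; C3 from attack on the lactone enolate anti to the C4 substituent; the carbinol carbon from the chair transition state of the ring-fixed boron enolate (anti aldol).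

Key step: step 4

Abbreviations: TBS = tert-butyldimethylsilyl; Ar = 4-(tert-butyldimethylsilyloxy)-3-methoxyphenyl. Ring positions follow oxolane numbering (O1, C2, C3 with the carbinol arm, C4 with the arylmethyl arm, C5).

Assumption: the sense of induction of the Sc(OTf)3/N,N'-dioxide catalyst for a 3-(arylmethyl)cyclobutanone is not derived here. The ligand is the C2-symmetric bis(N-oxide) built from pipecolic acid, 2,6-diisopropylaniline and a propane-1,3-diyl linker; it can be made from either (S)- or (R)-pipecolic acid, and the antipode that delivers the (R)-lactone is the one to be used.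

**Step 1**
Reactants: 1 eugenol (4-allyl-2-methoxyphenol)
Product: 2 tert-butyl(4-allyl-2-methoxyphenoxy)dimethylsilane
Conditions: TBSCl, imidazole, DMF, rt
Reagents that add atoms: tert-butyldimethylsilyl chloride, CC(C)(C)[Si](C)(C)Cl
Why: Imidazole-promoted O-silylation masks the phenol as an aryl silyl ether that should tolerate zinc, peracid, boron aldol, hydride and Lewis acid steps and is removed by fluoride at the end.

**Step 2**
Reactants: 2 tert-butyl(4-allyl-2-methoxyphenoxy)dimethylsilane; 3 trichloroacetyl chloride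
Product: 5 rac-2,2-dichloro-3-(Ar-methyl)cyclobutan-1-one, via dichloroketene 4 (not isolated)
Conditions: Zn–Cu couple, POCl3, Et2O, 35 °C
Reagents that add atoms: none
Why: Zinc-mediated 1,2-elimination of 3 gives dichloroketene, which undergoes thermal [2+2] cycloaddition with the terminal alkene, its carbonyl carbon bonding to the terminal CH2; the racemic ring stereocenter formed here loses its stereogenicity in step 3.

**Step 3**
Reactants: 5 rac-2,2-dichloro-3-(Ar-methyl)cyclobutan-1-one
Product: 6 3-(Ar-methyl)cyclobutan-1-one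
Conditions: Zn dust, AcOH, 50 °C
Reagents that add atoms: none
Why: Reductive dehalogenation of the α,α-dichloroketone through zinc enolates should leave the strained ketone intact and give the mirror-symmetric, prochiral cyclobutanone.

**Step 4**
Reactants: 6 3-(Ar-methyl)cyclobutan-1-one
Product: 8 (4R)-4-(Ar-methyl)oxolan-2-one, via Criegee adduct 7 (not isolated)
Conditions: Sc(OTf)3 (5 mol%), chiral N,N'-dioxide ligand (6 mol%), mCPBA (1.2 equiv), EtOAc, −20 °C
Reagents that add atoms: 3-chloroperoxybenzoic acid, OOC(=O)c1cccc(Cl)c1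
Why: The peracid adds to the Sc(OTf)3-activated carbonyl of 6 to give Criegee adduct 7, in which one ring CH2 group, held antiperiplanar to the O–O bond, migrates from carbon to oxygen as 3-chlorobenzoate leaves; this 1,2-shift forms the CH2–O bond and releases the strain of the four-membered ring. The closest known reaction type is the catalytic enantioselective Baeyer–Villiger desymmetrization of 3-substituted cyclobutanones. The five-membered lactone is closed by ring expansion (oxygen inserted between C1 and C4 of the cyclobutanone), a concerted migration with retention at the migrating carbon and not an exo or endo attack. The only new stereocenter, the carbon bearing the arylmethyl group, is not touched by the bond changes: it becomes stereogenic because the chiral scandium complex binds the Criegee adduct and aligns only one of the two enantiotopic CH2 groups for migration (catalyst control). The step needs enantiotopic-group selectivity and chemoselectivity for the ketone over the electron-rich arene; regioselectivity is not an issue because both α-carbons are identical CH2 groups, and the strained ketone should react at −20 °C well before the silylated guaiacyl ring can be oxidised.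

**Step 5**
Reactants: 9 vanillin (4-hydroxy-3-methoxybenzaldehyde)
Product: 10 4-(tert-butyldimethylsilyloxy)-3-methoxybenzaldehyde
Conditions: TBSCl, imidazole, DMF, rt
Reagents that add atoms: tert-butyldimethylsilyl chloride, CC(C)(C)[Si](C)(C)Cl
Why: O-silylation of the phenol gives an aldehyde partner carrying the same fluoride-labile protecting group as the lactone fragment.

**Step 6**
Reactants: 8 (4R)-4-(Ar-methyl)oxolan-2-one; 10 4-(tert-butyldimethylsilyloxy)-3-methoxybenzaldehyde
Product: 13 (3S,4R)-3-[(R)-Ar(hydroxy)methyl]-4-(Ar-methyl)oxolan-2-one, via boron enolate 11 (not isolated), via boron aldolate 12 (not isolated)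
Conditions: (c-C6H11)2BOTf, Et3N, CH2Cl2, −78 °C; then 10, −78 to 0 °C; then pH 7 buffer, MeOH, 30% H2O2, 0 °C
Reagents that add atoms: none
Why: Soft enolization gives the boron enolate whose geometry is fixed by the ring (α-ring carbon trans to O–B), so the boron aldol should pass through a tight Zimmerman–Traxler chair with the aryl group pseudo-equatorial to give the anti aldol, which is the (R)-carbinol, while the aldehyde attacks the enolate face anti to the C4 arylmethyl group and so sets the trans-3,4 relationship.

**Step 7**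
Reactants: 13 (3S,4R)-3-[(R)-Ar(hydroxy)methyl]-4-(Ar-methyl)oxolan-2-one
Product: 14 (3S,4R)-3-[(R)-Ar(tert-butyldimethylsilyloxy)methyl]-4-(Ar-methyl)oxolan-2-one
Conditions: TBSOTf, 2,6-lutidine, CH2Cl2, −78 to 0 °C
Reagents that add atoms: tert-butyldimethylsilyl trifluoromethanesulfonate, CC(C)(C)[Si](C)(C)OS(=O)(=O)C(F)(F)F
Why: Silylation of the secondary alcohol under non-nucleophilic base avoids retro-aldol, touches no stereocenter, and gives a bulky, weakly Lewis-basic benzylic ether for the next two steps.

**Step 8**
Reactants: 14 (3S,4R)-3-[(R)-Ar(tert-butyldimethylsilyloxy)methyl]-4-(Ar-methyl)oxolan-2-one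
Product: 15 (3S,4R)-3-[(R)-Ar(tert-butyldimethylsilyloxy)methyl]-4-(Ar-methyl)oxolan-2-ol (mixture of anomers)
Conditions: i-Bu2AlH (1.1 equiv), CH2Cl2, −78 °C; then MeOH, aq. KNaC4H4O6
Reagents that add atoms: none
Why: Partial reduction of the lactone stops at the lactol because the tetrahedral aluminium hemiacetal is stable at −78 °C; the anomeric mixture is of no consequence since that carbon becomes CH2 in step 9.

**Step 9**
Reactants: 15 (3S,4R)-3-[(R)-Ar(tert-butyldimethylsilyloxy)methyl]-4-(Ar-methyl)oxolan-2-ol
Product: 16 tert-butyl{(R)-Ar[(3R,4R)-4-(Ar-methyl)oxolan-3-yl]methoxy}dimethylsilane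
Conditions: Et3SiH (5 equiv), BF3·OEt2 (2 equiv), CH2Cl2, −78 °C
Reagents that add atoms: none
Why: Ionic hydrogenation of the lactol through the cyclic oxocarbenium ion, trapped by the silane, should be faster at −78 °C than ionization of the hindered benzylic silyl ether; it makes C2 a CH2 group without opening the ring, so the O1–C5 bond from step 4 and all three stereocenters are untouched.

**Step 10**
Reactants: 16 tert-butyl{(R)-Ar[(3R,4R)-4-(Ar-methyl)oxolan-3-yl]methoxy}dimethylsilane
Product: 17 (R)-(4-hydroxy-3-methoxyphenyl)[(3R,4R)-4-[(4-hydroxy-3-methoxyphenyl)methyl]oxolan-3-yl]methanol (CNP0234428.1)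
Conditions: Bu4NF (3.5 equiv), AcOH (3.5 equiv), THF, 0 °C to rt
Reagents that add atoms: none
Why: Fluoride cleaves the two aryl and the one benzylic Si–O bond in one operation, and the acetic acid buffer keeps the phenoxides protonated so that the p-hydroxybenzylic alcohol is not lost through a quinone methide.

**Compound list**
1 | eugenol (4-allyl-2-methoxyphenol) | C=CCc1ccc(O)c(OC)c1 | starting material
2 | tert-butyl(4-allyl-2-methoxyphenoxy)dimethylsilane | C=CCc1ccc(O[Si](C)(C)C(C)(C)C)c(OC)c1 | intermediate
3 | trichloroacetyl chloride | ClC(Cl)(Cl)C(=O)Cl | starting material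
4 | dichloroketene (formed in the flask) | O=C=C(Cl)Cl | intermediate
5 | rac-2,2-dichloro-3-{[4-(tert-butyldimethylsilyloxy)-3-methoxyphenyl]methyl}cyclobutan-1-one | O=C1CC(Cc2ccc(O[Si](C)(C)C(C)(C)C)c(OC)c2)C1(Cl)Cl | intermediate
6 | 3-{[4-(tert-butyldimethylsilyloxy)-3-methoxyphenyl]methyl}cyclobutan-1-one (achiral) | O=C1CC(Cc2ccc(O[Si](C)(C)C(C)(C)C)c(OC)c2)C1 | intermediate
7 | Criegee adduct, 3-(Ar-methyl)-1-hydroxycyclobutyl 3-chloroperoxybenzoate (formed in the flask) | OC1(OOC(=O)c2cccc(Cl)c2)CC(Cc2ccc(O[Si](C)(C)C(C)(C)C)c(OC)c2)C1 | intermediate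
8 | (4R)-4-{[4-(tert-butyldimethylsilyloxy)-3-methoxyphenyl]methyl}oxolan-2-one | COc1cc(C[C@H]2COC(=O)C2)ccc1O[Si](C)(C)C(C)(C)C | intermediate
9 | vanillin (4-hydroxy-3-methoxybenzaldehyde) | COc1cc(C=O)ccc1O | starting material
10 | 4-(tert-butyldimethylsilyloxy)-3-methoxybenzaldehyde | COc1cc(C=O)ccc1O[Si](C)(C)C(C)(C)C | intermediate
11 | boron enolate, dicyclohexyl{[(4R)-4-(Ar-methyl)-4,5-dihydrofuran-2-yl]oxy}borane (formed in the flask) | COc1cc(C[C@H]2COC(OB(C3CCCCC3)C3CCCCC3)=C2)ccc1O[Si](C)(C)C(C)(C)C | intermediate
12 | boron aldolate, O-dicyclohexylboryl derivative of 13 (formed in the flask) | COc1cc(C[C@H]2COC(=O)[C@@H]2[C@@H](OB(C3CCCCC3)C3CCCCC3)c2ccc(O[Si](C)(C)C(C)(C)C)c(OC)c2)ccc1O[Si](C)(C)C(C)(C)C | intermediate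
13 | (3S,4R)-3-[(R)-Ar(hydroxy)methyl]-4-(Ar-methyl)oxolan-2-one | COc1cc(C[C@H]2COC(=O)[C@@H]2[C@@H](O)c2ccc(O[Si](C)(C)C(C)(C)C)c(OC)c2)ccc1O[Si](C)(C)C(C)(C)C | intermediate
14 | (3S,4R)-3-[(R)-Ar(tert-butyldimethylsilyloxy)methyl]-4-(Ar-methyl)oxolan-2-one | COc1cc(C[C@H]2COC(=O)[C@@H]2[C@@H](O[Si](C)(C)C(C)(C)C)c2ccc(O[Si](C)(C)C(C)(C)C)c(OC)c2)ccc1O[Si](C)(C)C(C)(C)C | intermediate
15 | (3S,4R)-3-[(R)-Ar(tert-butyldimethylsilyloxy)methyl]-4-(Ar-methyl)oxolan-2-ol (mixture of anomers) | COc1cc(C[C@H]2COC(O)[C@@H]2[C@@H](O[Si](C)(C)C(C)(C)C)c2ccc(O[Si](C)(C)C(C)(C)C)c(OC)c2)ccc1O[Si](C)(C)C(C)(C)C | intermediate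
16 | tert-butyl{(R)-Ar[(3R,4R)-4-(Ar-methyl)oxolan-3-yl]methoxy}dimethylsilane | COc1cc(C[C@H]2COC[C@@H]2[C@@H](O[Si](C)(C)C(C)(C)C)c2ccc(O[Si](C)(C)C(C)(C)C)c(OC)c2)ccc1O[Si](C)(C)C(C)(C)C | intermediate
17 | (R)-(4-hydroxy-3-methoxyphenyl)[(3R,4R)-4-[(4-hydroxy-3-methoxyphenyl)methyl]oxolan-3-yl]methanol | COc1cc(C[C@H]2COC[C@@H]2[C@@H](O)c2ccc(O)c(OC)c2)ccc1O | target

**Step count**
Total: 10 steps. Longest linear sequence: 9 steps (1 → 2 → 5 → 6 → 8 → 13 → 14 → 15 → 16 → 17); step 5 is a one-step side branch.

**Steps most likely to fail**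

1. Step 4: the catalyst may discriminate too weakly between the two enantiotopic CH2 groups of a 3-(arylmethyl) substrate, or peracid may attack the arene. Fallback by resolution, setting out from 6 and returning at 8: uncatalysed oxidation of 6 (mCPBA, NaHCO3, CH2Cl2) would give the racemic lactone F1. AlMe3-mediated aminolysis with (S)-1-phenylethylamine would open it to the diastereomeric hydroxy amide F2 (3R acid part) and hydroxy amide F3 (3S acid part), to be separated by crystallisation or chromatography. Heating F2 with TsOH·H2O in toluene would close the lactone again to 8 and release the amine.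

2. Step 6: enolization by the boron triflate may be incomplete, or the chair transition state may give poor syn/anti discrimination at the carbinol carbon. Fallback by oxidation and catalyst-controlled reduction, setting out from 8 (with 10) and returning at 13: the lithium enolate aldol (LiN(i-Pr)2, THF, −78 °C) would give the trans lactone as 13 mixed with its carbinol epimer F4. Dess–Martin periodinane would converge both on keto lactone F5. Asymmetric transfer hydrogenation with RuCl(p-cymene)[(R,R)-TsDPEN] in HCO2H/Et3N should then set the (R)-carbinol by catalyst control, the epimerisable C3 staying in the favoured trans arrangement.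

3. Step 9: the Lewis acid may ionize the electron-rich benzylic silyloxy carbon, or the arylmethyl ring may capture the oxocarbenium ion (Friedel–Crafts) before the silane does. Fallback without acid, setting out from 14 and returning at 16: LiBH4 (THF, 0 °C to rt) would reduce the lactone to diol F6, and Mitsunobu cyclodehydration (PPh3, DIAD, THF) would close the oxolane to 16; whichever primary hydroxyl is activated, the same ring results.

**Further compounds**
F1 | step 4 | rac-4-{[4-(tert-butyldimethylsilyloxy)-3-methoxyphenyl]methyl}oxolan-2-one | COc1cc(CC2COC(=O)C2)ccc1O[Si](C)(C)C(C)(C)C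
F2 | step 4 | (3R)-4-hydroxy-3-(Ar-methyl)-N-[(1S)-1-phenylethyl]butanamide | COc1cc(C[C@@H](CO)CC(=O)N[C@@H](C)c2ccccc2)ccc1O[Si](C)(C)C(C)(C)C
F3 | step 4 | (3S)-4-hydroxy-3-(Ar-methyl)-N-[(1S)-1-phenylethyl]butanamide | COc1cc(C[C@H](CO)CC(=O)N[C@@H](C)c2ccccc2)ccc1O[Si](C)(C)C(C)(C)C
F4 | step 6 | (3S,4R)-3-[(S)-Ar(hydroxy)methyl]-4-(Ar-methyl)oxolan-2-one | COc1cc(C[C@H]2COC(=O)[C@@H]2[C@H](O)c2ccc(O[Si](C)(C)C(C)(C)C)c(OC)c2)ccc1O[Si](C)(C)C(C)(C)C
F5 | step 6 | (3S,4R)-3-(Ar-carbonyl)-4-(Ar-methyl)oxolan-2-one | COc1cc(C[C@H]2COC(=O)[C@@H]2C(=O)c2ccc(O[Si](C)(C)C(C)(C)C)c(OC)c2)ccc1O[Si](C)(C)C(C)(C)C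
F6 | step 9 | (2R,3R)-2-[(R)-Ar(tert-butyldimethylsilyloxy)methyl]-3-(Ar-methyl)butane-1,4-diol | COc1cc(C[C@@H](CO)[C@H](CO)[C@@H](O[Si](C)(C)C(C)(C)C)c2ccc(O[Si](C)(C)C(C)(C)C)c(OC)c2)ccc1O[Si](C)(C)C(C)(C)C
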